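## The problem

The target joins a 6-methoxy-2,8-dimethyl-2H-chromene (arene ring A, pyran ring B) through one methylene to C6 of a trans-fused 3a,7a-dimethylhexahydroinden-4-one (cyclohexenone ring C, cyclopentane ring D), and C2 of the chromene is a fully substituted carbon bearing O1, a methyl group, the alkene carbon C3 and that methylene. Ring C holds a tetrasubstituted enone (C4=O, C5=C6) whose C5 carries a 2-hydroxy-2-methylpropyl chain and whose carbonyl sits next to C3a, so that C3a and C7a are vicinal quaternary centres with trans methyl groups. Of the three stereocentres, C3a and C7a fix each other once ring D exists, whereas C2 lies beyond a methylene and an sp2 carbon and is out of reach of substrate control; the two halves therefore need independent sources of chirality and a union that scrambles neither. The C2–O1 bond is tertiary, allylic and conjugated with the arene through C3=C4, so any ring closure that ionises it racemises C2. The 2H-chromene is sensitive to acid and oxidants, both tertiary alcohols eliminate easily, the γ-hydrogens of the enone are acidic, and C7 is a neopentyl carbon where substitution is slow. The side-chain hydroxyl is 1,5 to any leaving group on the C6 methylene and 1,4 to the C4 carbonyl, so it must be masked while electrophiles sit at those positions. The key step is possible because the cis C3=C4 bond holds O1 close to arene carbon C8a (flanked by the C8 methyl and C4a) and because the oxygen is tertiary: the O1–C8a bond can be made by metal-mediated aryl–oxygen coupling without touching C2–O1 and with no β-hydrogen on the carbinol carbon.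

## Retrosynthesis

**35 to 34.** Only the O–Si bond of the side chain is cut. The triethylsilyl group is needed from step 10 onward and is kept through ring closure so that only one alkoxide can bind palladium. Its removal by fluoride asks nothing of the chromene.

**34 to 33 (key cut).** The aryl ether bond O1–C8a of ring B is cut, giving Z-alkenyl aryl triflate 33 with a free tertiary hydroxyl on the future C2. The neighbouring cuts are worse. Cutting C2–O1 (phenol onto an allylic cation, or oxa-6π closure of a dienone) makes the C2 centre without control. Cutting C4–C4a needs an aryl propargyl ether whose formation from a tertiary propargylic alcohol also passes through a planar C2. In 33 this region is acyclic and its only stereochemical content is C2 and the Z geometry. The forward step must form an aryl–oxygen bond from a tertiary alkoxide faster than the triflate is lost or the alkene isomerises.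

**33 to 32, then 28 + 31.** The Z double bond comes from alkyne 32 by syn addition of hydrogen. The C4–C4a bond is cut between the sp carbon and the arene, giving terminal alkyne 28 and iodo triflate 31. A Wittig olefination with a benzylic ylide would leave the geometry open; the alkyne route fixes it and joins two pieces of similar weight. The forward steps need the iodide to couple while the triflate survives, and the hydrogenation to stop at the alkene.

**31 to 30 to 29.** The triflate is cut back to the phenol and the C–I bond to 4-methoxy-2-methylphenol 29. The phenol oxygen marks C8a and directs the iodine to the only free ortho position.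

**28 to 27 to 26 to 25.** The terminal alkyne carbon is removed, leaving α-hydroxy aldehyde 27, which is traced through triol 26 to dioxolanone 25. A direct partial reduction of 25 cannot be relied on beside the enone. Full reduction and re-oxidation costs one step more but asks only for reactions that do not touch the C2–O bond.

**25 to 23 + 20; 23 to 21 + 22.** The bond between C2 and the methylene on C6 is cut with C2 as the nucleophile. The opposite polarity (an allyl metal from 20 adding to a methyl alkynyl ketone) offers no control at C2 and uncertain regiochemistry. This cut separates the two chiral halves: dioxolanone 23 takes C2 from (S)-lactic acid 21 (acetal with pivalaldehyde 22), and bromide 20 holds the two ring-fusion centres. The forward step needs SN2 attack of a hindered enolate on the allylic bromide to beat proton transfer.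

**20 to 19 to 18.** The enone is transposed. The C4 carbonyl and the C6 bromomethyl group of 20 are traced to tertiary allylic bromohydrin 19, and that to enone 18, which has its carbonyl at C6 (target numbering) and one carbon less. Building 20 directly would need an aldol closure onto the hindered C4 ketone and an oxygenated ketone on the other arm. 18 is instead the natural aldol product of a non-enolisable aldehyde. The forward steps are 1,2-addition of a bromomethyl carbanion and an oxidative 1,3-shift.

**18 to 17 to 16 to 15.** The C4=C5 bond of ring C is cut by retro-aldol condensation to keto aldehyde 17, then back to alcohol 16 and its 4-methoxybenzyl ether 15. Only the enolate on the side-chain side of the ketone can close a six-membered ring, so the closure has one possible course.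

**15 to 10 + 13; 13 to 11.** The C6–C7 bond is cut with C7 as the nucleophile. Making neopentyl C7 the electrophile would require SN2 at a neopentyl carbon in a carbon–carbon bond-forming step. As an organolithium from iodide 10 it attacks N-methoxy-N-methylamide 13 without that handicap. Amide 13 brings C5, C6 and the whole side chain with its oxygen, and comes from lactone 11.

**10 to 9 to 8 to 7.** These are functional group changes on a C2-symmetric scaffold: iodide from alcohol 9, mono-ether 9 from diol 8, diol from diester 7. Because the two arms of 8 are homotopic, the first differentiation needs no selectivity.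

**7 to 3 + 4; 3 to 1 + 2.** Both ring-D bonds at the quaternary carbons (C3a–C3, C7a–C1) are cut, leading to dimenthyl 2,3-dimethylsuccinate 3 and 1-bromo-3-chloropropane 4. Diester 3 comes from acid 1 and two molecules of (−)-menthol 2, one for each carboxyl group. The forward step must set two quaternary centres trans and in one absolute sense.

## Roads not taken

Alternative 1: Stereoablative double alkylation of a succinate dienolate as the strategic step.
- Cut: both ring-D bonds at the quaternary carbons (C3a–C3 and C7a–C1), back to an open-chain 2,3-dimethylsuccinate and a three-carbon dihalide.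
- Forward: the dilithium bis-enolate of 3, made from any stereoisomer mixture because both α-centres become trigonal, is alkylated twice by 4 to give the C2-symmetric diester A1.
- Merits: one operation sets both quaternary centres and their trans relation from a cheap acid; the auxiliary is recovered; the C2 axis makes the ester arms homotopic.
- Weak points: facial control by a remote menthyl group over a tetrasubstituted enolate is not assured. The step solves only ring D; ring C, the union with the lactate half and the closure of ring B stay open, and the last is where C2 can be lost.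
- Comparison: this road is absorbed, not rejected; the same reaction is step 2 of the route and A1 is compound 7. As a place to carry risk it is better than the chosen key step, since it is tested at step 2 on cheap material and the etherification only at step 21. Against that, the chosen late step creates no stereocentre and has close analogy in the cyclisation of simpler tertiary alcohols. The chosen plan also starts its reasoning from the most fragile bond of the target, not the most robust ring.

Alternative 2: Acylium-triggered bicyclisation of an E-tetrasubstituted olefin.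
- Cut: rings C and D together, at C3a–C4 and C7a–C1, unfolding the hydrindanone into acyclic acid chloride A3 with an E-configured C3a=C7a olefin and an allylsilane terminus.
- Forward: SnCl4 ionises A3, acylium carbon C4 attacks C3a (six-membered ring), and the tertiary cation at C7a is trapped by the allylsilane (five-membered ring) to give keto ester A2.
- Merits: both carbocycles and both quaternary centres arise in one step, and anti addition across the E olefin gives the trans fusion. The acetate arm on C5 of A2 is two methyl additions from the side-chain alcohol. In bonds formed per step it is clearly better than steps 2 to 9 of the chosen route.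
- Weak points: a stereodefined tetrasubstituted olefin with two different chains is itself hard to make. Absolute configuration must be relayed from the single, epimerisable centre at C5 of A3. Proton loss from the C7a cation competes with closure to a quaternary centre. A2 carries a vinyl group on C1 that the target lacks, and it lacks the C5=C6 bond and the carbon on C6, so corrective steps follow.
- Comparison: the chosen plan spends more steps on the carbocycles, but each quaternary centre has a defined source, no carbon is added only to be removed, and its strategic step addresses the heterocycle, which this alternative does not.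

Alternative 3: Radical 6-endo ynone closure with in-situ methallyl transfer.
- Cut: ring C at C6–C7, and the bond from C5 to the first side-chain carbon.
- Forward: neopentyl iodide A5, an ynone reachable from diol 8, gives the C7 radical, which adds 6-endo to the β-carbon C6. The α-keto vinyl radical at C5 is allylated by stannane A6 to give enone A4.
- Merits: a radical ignores the neopentyl hindrance at C7, and the tetrasubstituted enone forms with both substituents in one step. A4 would replace compounds 15 to 19, so for ring C it is the shorter road, and it avoids the organolithium chemistry of step 7.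
- Weak points: there is no close model for 6-endo against 5-exo attack, or for bimolecular allyl transfer to a short-lived vinyl radical against 1,5-hydrogen transfer. The methallyl group of A4 must later be hydrated next to an enone that is itself vulnerable under hydrogen-atom-transfer conditions. Stoichiometric tin must be removed.
- Comparison: the chosen plan gives up that brevity for polar steps with direct analogy and a side chain that arrives from lactone 11 with its oxygen in place. Like the other two, this alternative says nothing about closing ring B without losing C2.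

Key step: step 21

Assumption: the (−)-menthyl esters are taken to steer the double alkylation of the tetrasubstituted dienolate in the same facial sense as for unsubstituted succinate, towards the (1S,2S) diester; the diastereomers are separable in any case.

## Route

Step 1
Reactants: 1 2,3-dimethylsuccinic acid (stereoisomer mixture); 2 (−)-menthol, (1R,2S,5R)
Product: 3 bis[(1R,2S,5R)-menthyl] 2,3-dimethylsuccinate (stereoisomer mixture at C2/C3)
Conditions: 2 (2.2 equiv in all), TsOH (cat.), toluene, reflux, Dean–Stark
Reagents that add atoms: (−)-menthol (second equivalent of 2), CC(C)[C@@H]1CC[C@@H](C)C[C@H]1O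
Why: Twofold Fischer esterification driven by azeotropic removal of water, each carboxyl group taking up one molecule of menthol; the configuration at C2 and C3 is irrelevant because both centres become trigonal in step 2.

Step 2
Reactants: 3 bis[(1R,2S,5R)-menthyl] 2,3-dimethylsuccinate; 4 1-bromo-3-chloropropane
Product: 7 bis[(1R,2S,5R)-menthyl] (1S,2S)-1,2-dimethylcyclopentane-1,2-dicarboxylate, via dilithium bis-enolate 5 (not isolated), via chloropropyl lithium enolate 6 (not isolated)
Conditions: LiN(iPr)2 (2.3 equiv), THF, −78 to −20 °C; then 4, DMPU, −78 °C to rt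
Reagents that add atoms: none
Why: Double enolate alkylation of a succinate dienolate: the bromide end reacts first and the tethered chloride then closes ring D by 5-exo-tet displacement. The menthyl groups shield one face of each enolate carbon and should favour the trans (1S,2S) diester, which is a diastereomer of the (1R,2R) and cis isomers and can be purified by crystallisation or chromatography.

Step 3
Reactants: 7 bis[(1R,2S,5R)-menthyl] (1S,2S)-1,2-dimethylcyclopentane-1,2-dicarboxylate
Product: 8 [(1S,2S)-1,2-dimethylcyclopentane-1,2-diyl]dimethanol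
Conditions: LiAlH4, THF, 0 °C to reflux; aqueous potassium sodium tartrate
Reagents that add atoms: none
Why: Hydride reduction of both hindered esters gives the C2-symmetric diol and releases the auxiliary for recovery; the quaternary centres cannot epimerise.

Step 4
Reactants: 8 [(1S,2S)-1,2-dimethylcyclopentane-1,2-diyl]dimethanol
Product: 9 {(1S,2S)-2-[(4-methoxybenzyloxy)methyl]-1,2-dimethylcyclopentyl}methanol
Conditions: NaH (1.0 equiv), THF/DMF, 0 °C; 4-methoxybenzyl chloride (1.0 equiv), Bu4NI (cat.), rt
Reagents that add atoms: 4-methoxybenzyl chloride, COc1ccc(CCl)cc1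
Why: Williamson etherification; the two hydroxyl groups are homotopic through the C2 axis, so mono-alkylation gives a single compound, and unreacted diol can be returned to the step.

Step 5
Reactants: 9 {(1S,2S)-2-[(4-methoxybenzyloxy)methyl]-1,2-dimethylcyclopentyl}methanol
Product: 10 1-({[(1S,2S)-2-(iodomethyl)-1,2-dimethylcyclopentyl]methoxy}methyl)-4-methoxybenzene
Conditions: I2, PPh3, imidazole, toluene, 80 °C
Reagents that add atoms: iodine, II
Why: Appel-type iodination through the alkoxyphosphonium salt; SN2 at the neopentyl carbon is slow but feasible at this temperature. Participation by the ether oxygen is disfavoured because it would create a trans-fused bicyclo[3.3.0] oxonium ion.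

Step 6
Reactants: 11 5,5-dimethyldihydrofuran-2(3H)-one
Product: 13 N-methoxy-N,4-dimethyl-4-(triethylsilyloxy)pentanamide, via hydroxy amide 12 (not isolated)
Conditions: MeNH(OMe)·HCl, i-PrMgCl, THF, −20 to 0 °C; aqueous work-up; then Et3SiOTf, 2,6-lutidine, CH2Cl2, −78 to 0 °C
Reagents that add atoms: N,O-dimethylhydroxylamine hydrochloride, CNOC.Cl; triethylsilyl trifluoromethanesulfonate, CC[Si](CC)(CC)OS(=O)(=O)C(F)(F)F
Why: Aminolysis of the lactone by the magnesium amide gives the N-methoxy-N-methylamide; immediate silylation of the tertiary alcohol prevents relactonisation and installs the group that protects the side chain until the last step.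

Step 7
Reactants: 10 1-({[(1S,2S)-2-(iodomethyl)-1,2-dimethylcyclopentyl]methoxy}methyl)-4-methoxybenzene; 13 N-methoxy-N,4-dimethyl-4-(triethylsilyloxy)pentanamide
Product: 15 1-{(1R,2S)-2-[(4-methoxybenzyloxy)methyl]-1,2-dimethylcyclopentyl}-5-methyl-5-(triethylsilyloxy)hexan-2-one, via neopentyl-type alkyllithium 14 (not isolated)
Conditions: t-BuLi (2.1 equiv), Et2O/pentane, −78 °C; then 13, −78 to 0 °C; aqueous NH4Cl
Reagents that add atoms: none
Why: Iodine–lithium exchange gives a primary organolithium that has no β-hydrogen to lose and no ring to close. Acylation of the N-methoxy-N-methylamide stops at the ketone through the chelated tetrahedral intermediate, so C7 acts as the nucleophile and no carbon–carbon bond has to be made by substitution at a neopentyl carbon.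

Step 8
Reactants: 15 1-{(1R,2S)-2-[(4-methoxybenzyloxy)methyl]-1,2-dimethylcyclopentyl}-5-methyl-5-(triethylsilyloxy)hexan-2-one
Product: 16 1-[(1R,2S)-2-(hydroxymethyl)-1,2-dimethylcyclopentyl]-5-methyl-5-(triethylsilyloxy)hexan-2-one
Conditions: DDQ, CH2Cl2/pH 7 buffer, 0 °C to rt
Reagents that add atoms: none
Why: Oxidative cleavage of the 4-methoxybenzyl ether by hydride abstraction and hydrolysis of the oxocarbenium ion; the silyl ether and the ketone are inert, and any cyclic hemiketal of 16 is in equilibrium with the open form.

Step 9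
Reactants: 16 1-[(1R,2S)-2-(hydroxymethyl)-1,2-dimethylcyclopentyl]-5-methyl-5-(triethylsilyloxy)hexan-2-one
Product: 18 (3aR,7aR)-3a,7a-dimethyl-6-[2-methyl-2-(triethylsilyloxy)propyl]-1,2,3,3a,4,7a-hexahydro-5H-inden-5-one, via keto aldehyde 17 (not isolated)
Conditions: Dess–Martin periodinane, NaHCO3, CH2Cl2, 0 °C to rt; filtration; then KOH, MeOH, rt to 40 °C
Reagents that add atoms: none
Why: Oxidation gives a non-enolisable neopentyl aldehyde. In the intramolecular aldol condensation only the enolate on the side-chain side of the ketone can form a six-membered ring (the ring-side enolate would give a four-membered ring), and E1cB loss of water completes ring C with the trans fusion already fixed.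

Step 10
Reactants: 18 (3aR,7aR)-3a,7a-dimethyl-6-[2-methyl-2-(triethylsilyloxy)propyl]-1,2,3,3a,4,7a-hexahydro-5H-inden-5-one
Product: 19 (3aR,7aR)-5-(bromomethyl)-3a,7a-dimethyl-6-[2-methyl-2-(triethylsilyloxy)propyl]-2,3,3a,4,5,7a-hexahydro-1H-inden-5-ol (C5 epimers)
Conditions: CH2Br2, n-BuLi (added last, slowly), THF, −78 °C; AcOH, −78 °C
Reagents that add atoms: dibromomethane, BrCBr
Why: Bromomethyllithium, formed by bromine–lithium exchange in the presence of the enone, adds 1,2 to the carbonyl as hard organolithium reagents do. The cold acidic quench keeps the bromohydrin from closing to the epoxide, and the new carbinol centre is destroyed in step 11.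

Step 11
Reactants: 19 (3aR,7aR)-5-(bromomethyl)-3a,7a-dimethyl-6-[2-methyl-2-(triethylsilyloxy)propyl]-2,3,3a,4,5,7a-hexahydro-1H-inden-5-ol
Product: 20 (3aS,7aR)-6-(bromomethyl)-3a,7a-dimethyl-5-[2-methyl-2-(triethylsilyloxy)propyl]-1,2,3,3a,7,7a-hexahydro-4H-inden-4-one
Conditions: pyridinium chlorochromate, NaOAc, 4 Å molecular sieves, CH2Cl2, rt
Reagents that add atoms: pyridinium chlorochromate, [O-][Cr](=O)(=O)Cl.c1cc[nH+]cc1
Why: Oxidative 1,3-transposition of a tertiary allylic alcohol (Babler–Dauben oxidation): the chromate ester shifts [3,3] to the secondary allylic position and is oxidised there. This puts the carbonyl at C4, the double bond at C5=C6 and the bromomethyl group on C6.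

Step 12
Reactants: 21 (S)-lactic acid; 22 pivalaldehyde
Product: 23 (2S,5S)-2-tert-butyl-5-methyl-1,3-dioxolan-4-one
Conditions: TsOH (cat.), H2SO4 (cat.), pentane, reflux, Dean–Stark; crystallisation from pentane/Et2O at low temperature
Reagents that add atoms: none
Why: Acid-catalysed acetalisation under thermodynamic control favours the cis acetal, which is freed of the trans isomer by crystallisation; the acetal carbon now stores the chirality of lactic acid.

Step 13
Reactants: 23 (2S,5S)-2-tert-butyl-5-methyl-1,3-dioxolan-4-one; 20 (3aS,7aR)-6-(bromomethyl)-3a,7a-dimethyl-5-[2-methyl-2-(triethylsilyloxy)propyl]-1,2,3,3a,7,7a-hexahydro-4H-inden-4-one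
Product: 25 (2S,5R)-2-tert-butyl-5-({(3aS,7aR)-3a,7a-dimethyl-5-[2-methyl-2-(triethylsilyloxy)propyl]-4-oxo-2,3,3a,4,7,7a-hexahydro-1H-inden-6-yl}methyl)-5-methyl-1,3-dioxolan-4-one, via lithium enolate 24 (not isolated)
Conditions: 23 (1.6 equiv), LiN(iPr)2 (1.5 equiv), THF, −78 °C; then 20, DMPU, −78 to −40 °C
Reagents that add atoms: none
Why: Enolate alkylation with self-regeneration of the stereocentre: the lactate carbon becomes trigonal, the tert-butyl group on the acetal carbon blocks one face, and the allylic bromide enters anti to it, in the place of the former hydrogen. This gives the (5R) quaternary centre that becomes C2 of the chromene; the β-carbon of the enone is fully substituted, which disfavours conjugate addition.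

Step 14
Reactants: 25 (2S,5R)-2-tert-butyl-5-({(3aS,7aR)-3a,7a-dimethyl-5-[2-methyl-2-(triethylsilyloxy)propyl]-4-oxo-2,3,3a,4,7,7a-hexahydro-1H-inden-6-yl}methyl)-5-methyl-1,3-dioxolan-4-one
Product: 26 (2R)-3-{(3aS,7aR)-4-hydroxy-3a,7a-dimethyl-5-[2-methyl-2-(triethylsilyloxy)propyl]-2,3,3a,4,7,7a-hexahydro-1H-inden-6-yl}-2-methylpropane-1,2-diol (C4 epimers)
Conditions: LiAlH4, Et2O, 0 °C; aqueous potassium sodium tartrate
Reagents that add atoms: none
Why: Hydride reduction opens the acyl acetal to the primary/tertiary 1,2-diol (the acetal carbon leaves as neopentyl alcohol) and reduces the enone carbonyl 1,2. The epimeric allylic carbinol is removed in step 15, and the C–O bond at the future C2 is not touched.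

Step 15
Reactants: 26 (2R)-3-{(3aS,7aR)-4-hydroxy-3a,7a-dimethyl-5-[2-methyl-2-(triethylsilyloxy)propyl]-2,3,3a,4,7,7a-hexahydro-1H-inden-6-yl}-2-methylpropane-1,2-diol
Product: 27 (2R)-3-{(3aS,7aR)-3a,7a-dimethyl-5-[2-methyl-2-(triethylsilyloxy)propyl]-4-oxo-2,3,3a,4,7,7a-hexahydro-1H-inden-6-yl}-2-hydroxy-2-methylpropanal
Conditions: (COCl)2, DMSO, CH2Cl2, −78 °C; Et3N, −78 to 0 °C
Reagents that add atoms: none
Why: Swern oxidation converts the primary alcohol to the aldehyde and the hindered allylic alcohol back to the enone in one operation. Activated DMSO does not cleave 1,2-diols, the tertiary alcohol cannot be oxidised, and the aldehyde α-carbon is quaternary and cannot epimerise.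

Step 16
Reactants: 27 (2R)-3-{(3aS,7aR)-3a,7a-dimethyl-5-[2-methyl-2-(triethylsilyloxy)propyl]-4-oxo-2,3,3a,4,7,7a-hexahydro-1H-inden-6-yl}-2-hydroxy-2-methylpropanal
Product: 28 (3aS,7aR)-6-[(2R)-2-hydroxy-2-methylbut-3-yn-1-yl]-3a,7a-dimethyl-5-[2-methyl-2-(triethylsilyloxy)propyl]-1,2,3,3a,7,7a-hexahydro-4H-inden-4-one
Conditions: dimethyl (1-diazo-2-oxopropyl)phosphonate, K2CO3, MeOH, 0 °C to rt
Reagents that add atoms: dimethyl (1-diazo-2-oxopropyl)phosphonate, COP(=O)(OC)C(=[N+]=[N-])C(C)=O
Why: Ohira–Bestmann homologation: the diazophosphonate anion adds to the aldehyde, loss of phosphate gives a diazoalkene, and this loses nitrogen and rearranges to the terminal alkyne. The hindered conjugated ketone does not react.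

Step 17
Reactants: 29 4-methoxy-2-methylphenol
Product: 30 2-iodo-4-methoxy-6-methylphenol
Conditions: N-iodosuccinimide, CF3CO2H (cat.), MeCN, 0 °C
Reagents that add atoms: N-iodosuccinimide, O=C1CCC(=O)N1I
Why: Electrophilic aromatic iodination directed by the hydroxyl group to its only free ortho position; para is blocked by methoxy and the other ortho position by methyl.

Step 18
Reactants: 30 2-iodo-4-methoxy-6-methylphenol
Product: 31 2-iodo-4-methoxy-6-methylphenyl trifluoromethanesulfonate
Conditions: (CF3SO2)2O, pyridine, CH2Cl2, 0 °C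
Reagents that add atoms: trifluoromethanesulfonic anhydride, O=S(=O)(OS(=O)(=O)C(F)(F)F)C(F)(F)F
Why: O-sulfonylation of the phenol; the triflate turns the phenolic carbon into the future electrophilic C8a and stays inert during the alkyne coupling.

Step 19
Reactants: 28 (3aS,7aR)-6-[(2R)-2-hydroxy-2-methylbut-3-yn-1-yl]-3a,7a-dimethyl-5-[2-methyl-2-(triethylsilyloxy)propyl]-1,2,3,3a,7,7a-hexahydro-4H-inden-4-one; 31 2-iodo-4-methoxy-6-methylphenyl trifluoromethanesulfonate
Product: 32 2-[(3R)-4-{(3aS,7aR)-3a,7a-dimethyl-5-[2-methyl-2-(triethylsilyloxy)propyl]-4-oxo-2,3,3a,4,7,7a-hexahydro-1H-inden-6-yl}-3-hydroxy-3-methylbut-1-yn-1-yl]-4-methoxy-6-methylphenyl trifluoromethanesulfonate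
Conditions: PdCl2(PPh3)2 (3 mol %), CuI (5 mol %), Et3N, THF, rt
Reagents that add atoms: none
Why: Sonogashira coupling; oxidative addition into the C–I bond is much faster than into the C–OTf bond at room temperature, so only the iodide is replaced, and the free tertiary propargylic alcohol is tolerated.

Step 20
Reactants: 32 the aryl alkyne of step 19
Product: 33 2-[(1Z,3R)-4-{(3aS,7aR)-3a,7a-dimethyl-5-[2-methyl-2-(triethylsilyloxy)propyl]-4-oxo-2,3,3a,4,7,7a-hexahydro-1H-inden-6-yl}-3-hydroxy-3-methylbut-1-en-1-yl]-4-methoxy-6-methylphenyl trifluoromethanesulfonate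
Conditions: H2 (1 atm), Pd/CaCO3 poisoned with Pb(OAc)2, quinoline, EtOAc, rt
Reagents that add atoms: none
Why: Syn addition of hydrogen on the poisoned palladium surface gives the Z alkene; the aryl triflate and the tetrasubstituted enone are not reduced under these conditions.

Step 21
Reactants: 33 the Z-alkenyl aryl triflate of step 20
Product: 34 (3aS,7aR)-6-{[(2R)-6-methoxy-2,8-dimethyl-2H-chromen-2-yl]methyl}-3a,7a-dimethyl-5-[2-methyl-2-(triethylsilyloxy)propyl]-1,2,3,3a,7,7a-hexahydro-4H-inden-4-one
Conditions: Pd(OAc)2 (5 mol %), 2-(di-tert-butylphosphino)-1,1'-binaphthyl (6 mol %), Cs2CO3 (1.5 equiv), toluene, 80 °C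
Reagents that add atoms: none
Why: This is a palladium-catalysed intramolecular aryl etherification (Buchwald–Hartwig-type C–O coupling); the closest known case is the cyclisation of tertiary alcohols carrying an ortho-halo- or triflyloxyaryl group to 2,2-disubstituted chromans. Zerovalent palladium, formed in situ from Pd(OAc)2 and the phosphine, inserts into the C8a–OTf bond. Carbonate then removes the proton of the coordinated tertiary hydroxyl to give a seven-membered aryl alkoxide complex of divalent palladium, and C–O reductive elimination forms the O1–C8a bond and closes ring B. The closure is a six-membered heterocyclisation by ipso substitution at an arene carbon, with the leaving group outside the new ring. No stereocentre is created: C2 keeps the configuration set in step 13 because its C–O bond is never broken, and the Z geometry from step 20 brings O1 within reach of C8a. The step needs reductive elimination to win over cleavage of the triflate at sulfur, over β-carbon elimination of the homoallylic tertiary alkoxide, and over Z to E isomerisation. β-Hydride elimination is impossible at a tertiary alkoxide, the bulky electron-rich biarylphosphine accelerates C–O reductive elimination, and Cs2CO3 is poorly soluble in toluene and only weakly nucleophilic towards the sulfonyl group. The side-chain alcohol is silylated, so only one alkoxide can bind to palladium.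

Step 22
Reactants: 34 the chromene silyl ether of step 21
Product: 35 (3aS,7aR)-5-(2-hydroxy-2-methylpropyl)-6-{[(2R)-6-methoxy-2,8-dimethyl-2H-chromen-2-yl]methyl}-3a,7a-dimethyl-1,2,3,3a,7,7a-hexahydro-4H-inden-4-one (CNP0295366.2)
Conditions: Bu4NF, THF, rt to 40 °C
Reagents that add atoms: none
Why: Fluoride cleaves the Si–O bond, driven by the strength of the Si–F bond; the weakly basic conditions leave the acid-sensitive chromene, the enone and both tertiary carbinol centres untouched.

## Compound list

1 | 2,3-dimethylsuccinic acid (stereoisomer mixture) | CC(C(=O)O)C(C)C(=O)O | starting material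
2 | (−)-menthol, (1R,2S,5R)-5-methyl-2-(propan-2-yl)cyclohexan-1-ol | CC(C)[C@@H]1CC[C@@H](C)C[C@H]1O | starting material
3 | bis[(1R,2S,5R)-menthyl] 2,3-dimethylsuccinate (mixture at C2/C3) | CC(C)[C@@H]1CC[C@@H](C)C[C@H]1OC(=O)C(C)C(C)C(=O)O[C@@H]1C[C@H](C)CC[C@H]1C(C)C | intermediate
4 | 1-bromo-3-chloropropane | ClCCCBr | starting material
5 | dilithium bis-enolate of 3 | CC(C)[C@@H]1CC[C@@H](C)C[C@H]1OC(O[Li])=C(C)C(C)=C(O[Li])O[C@@H]1C[C@H](C)CC[C@H]1C(C)C | intermediate (not isolated)
6 | lithium enolate of bis[(1R,2S,5R)-menthyl] (2S)-2-(3-chloropropyl)-2,3-dimethylsuccinate | CC(C)[C@@H]1CC[C@@H](C)C[C@H]1OC(=O)[C@@](C)(CCCCl)C(C)=C(O[Li])O[C@@H]1C[C@H](C)CC[C@H]1C(C)C | intermediate (not isolated)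
7 | bis[(1R,2S,5R)-menthyl] (1S,2S)-1,2-dimethylcyclopentane-1,2-dicarboxylate | CC(C)[C@@H]1CC[C@@H](C)C[C@H]1OC(=O)[C@@]2(C)CCC[C@]2(C)C(=O)O[C@@H]1C[C@H](C)CC[C@H]1C(C)C | intermediate
8 | [(1S,2S)-1,2-dimethylcyclopentane-1,2-diyl]dimethanol | OC[C@@]1(C)CCC[C@]1(C)CO | intermediate
9 | {(1S,2S)-2-[(4-methoxybenzyloxy)methyl]-1,2-dimethylcyclopentyl}methanol | COc1ccc(COC[C@@]2(C)CCC[C@]2(C)CO)cc1 | intermediate
10 | 1-({[(1S,2S)-2-(iodomethyl)-1,2-dimethylcyclopentyl]methoxy}methyl)-4-methoxybenzene | COc1ccc(COC[C@@]2(C)CCC[C@]2(C)CI)cc1 | intermediate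
11 | 5,5-dimethyldihydrofuran-2(3H)-one | CC1(C)CCC(=O)O1 | starting material
12 | 4-hydroxy-N-methoxy-N,4-dimethylpentanamide | CON(C)C(=O)CCC(C)(C)O | intermediate (not isolated)
13 | N-methoxy-N,4-dimethyl-4-(triethylsilyloxy)pentanamide | CON(C)C(=O)CCC(C)(C)O[Si](CC)(CC)CC | intermediate
14 | ({(1S,2S)-2-[(4-methoxybenzyloxy)methyl]-1,2-dimethylcyclopentyl}methyl)lithium | COc1ccc(COC[C@@]2(C)CCC[C@]2(C)C[Li])cc1 | intermediate (not isolated)
15 | 1-{(1R,2S)-2-[(4-methoxybenzyloxy)methyl]-1,2-dimethylcyclopentyl}-5-methyl-5-(triethylsilyloxy)hexan-2-one | COc1ccc(COC[C@@]2(C)CCC[C@]2(C)CC(=O)CCC(C)(C)O[Si](CC)(CC)CC)cc1 | intermediate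
16 | 1-[(1R,2S)-2-(hydroxymethyl)-1,2-dimethylcyclopentyl]-5-methyl-5-(triethylsilyloxy)hexan-2-one | OC[C@@]1(C)CCC[C@]1(C)CC(=O)CCC(C)(C)O[Si](CC)(CC)CC | intermediate
17 | (1S,2R)-1,2-dimethyl-2-[5-methyl-2-oxo-5-(triethylsilyloxy)hexyl]cyclopentane-1-carbaldehyde | O=C[C@@]1(C)CCC[C@]1(C)CC(=O)CCC(C)(C)O[Si](CC)(CC)CC | intermediate (not isolated)
18 | (3aR,7aR)-3a,7a-dimethyl-6-[2-methyl-2-(triethylsilyloxy)propyl]-1,2,3,3a,4,7a-hexahydro-5H-inden-5-one | O=C1C[C@@]2(C)CCC[C@]2(C)C=C1CC(C)(C)O[Si](CC)(CC)CC | intermediate
19 | (3aR,7aR)-5-(bromomethyl)-3a,7a-dimethyl-6-[2-methyl-2-(triethylsilyloxy)propyl]-2,3,3a,4,5,7a-hexahydro-1H-inden-5-ol (C5 epimers) | OC1(CBr)C[C@@]2(C)CCC[C@]2(C)C=C1CC(C)(C)O[Si](CC)(CC)CC | intermediate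
20 | (3aS,7aR)-6-(bromomethyl)-3a,7a-dimethyl-5-[2-methyl-2-(triethylsilyloxy)propyl]-1,2,3,3a,7,7a-hexahydro-4H-inden-4-one | BrCC1=C(CC(C)(C)O[Si](CC)(CC)CC)C(=O)[C@@]2(C)CCC[C@]2(C)C1 | intermediate
21 | (S)-lactic acid | C[C@H](O)C(=O)O | starting material
22 | pivalaldehyde | CC(C)(C)C=O | starting material
23 | (2S,5S)-2-tert-butyl-5-methyl-1,3-dioxolan-4-one | C[C@@H]1O[C@H](C(C)(C)C)OC1=O | intermediate
24 | lithium (2S)-2-tert-butyl-5-methyl-1,3-dioxol-4-olate | CC1=C(O[Li])O[C@@H](C(C)(C)C)O1 | intermediate (not isolated)
25 | (2S,5R)-2-tert-butyl-5-({(3aS,7aR)-3a,7a-dimethyl-5-[2-methyl-2-(triethylsilyloxy)propyl]-4-oxo-2,3,3a,4,7,7a-hexahydro-1H-inden-6-yl}methyl)-5-methyl-1,3-dioxolan-4-one | C[C@]1(CC2=C(CC(C)(C)O[Si](CC)(CC)CC)C(=O)[C@@]3(C)CCC[C@]3(C)C2)O[C@H](C(C)(C)C)OC1=O | intermediate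
26 | (2R)-3-{(3aS,7aR)-4-hydroxy-3a,7a-dimethyl-5-[2-methyl-2-(triethylsilyloxy)propyl]-2,3,3a,4,7,7a-hexahydro-1H-inden-6-yl}-2-methylpropane-1,2-diol (C4 epimers) | C[C@](O)(CO)CC1=C(CC(C)(C)O[Si](CC)(CC)CC)C(O)[C@@]2(C)CCC[C@]2(C)C1 | intermediate
27 | (2R)-3-{(3aS,7aR)-3a,7a-dimethyl-5-[2-methyl-2-(triethylsilyloxy)propyl]-4-oxo-2,3,3a,4,7,7a-hexahydro-1H-inden-6-yl}-2-hydroxy-2-methylpropanal | C[C@](O)(C=O)CC1=C(CC(C)(C)O[Si](CC)(CC)CC)C(=O)[C@@]2(C)CCC[C@]2(C)C1 | intermediate
28 | (3aS,7aR)-6-[(2R)-2-hydroxy-2-methylbut-3-yn-1-yl]-3a,7a-dimethyl-5-[2-methyl-2-(triethylsilyloxy)propyl]-1,2,3,3a,7,7a-hexahydro-4H-inden-4-one | C[C@](O)(C#C)CC1=C(CC(C)(C)O[Si](CC)(CC)CC)C(=O)[C@@]2(C)CCC[C@]2(C)C1 | intermediate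
29 | 4-methoxy-2-methylphenol | COc1ccc(O)c(C)c1 | starting material
30 | 2-iodo-4-methoxy-6-methylphenol | COc1cc(C)c(O)c(I)c1 | intermediate
31 | 2-iodo-4-methoxy-6-methylphenyl trifluoromethanesulfonate | COc1cc(C)c(OS(=O)(=O)C(F)(F)F)c(I)c1 | intermediate
32 | 2-[(3R)-4-{(3aS,7aR)-3a,7a-dimethyl-5-[2-methyl-2-(triethylsilyloxy)propyl]-4-oxo-2,3,3a,4,7,7a-hexahydro-1H-inden-6-yl}-3-hydroxy-3-methylbut-1-yn-1-yl]-4-methoxy-6-methylphenyl trifluoromethanesulfonate | COc1cc(C)c(OS(=O)(=O)C(F)(F)F)c(c1)C#C[C@](C)(O)CC1=C(CC(C)(C)O[Si](CC)(CC)CC)C(=O)[C@@]2(C)CCC[C@]2(C)C1 | intermediate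
33 | 2-[(1Z,3R)-4-{(3aS,7aR)-3a,7a-dimethyl-5-[2-methyl-2-(triethylsilyloxy)propyl]-4-oxo-2,3,3a,4,7,7a-hexahydro-1H-inden-6-yl}-3-hydroxy-3-methylbut-1-en-1-yl]-4-methoxy-6-methylphenyl trifluoromethanesulfonate | COc1cc(C)c(OS(=O)(=O)C(F)(F)F)c(c1)/C=C\[C@](C)(O)CC1=C(CC(C)(C)O[Si](CC)(CC)CC)C(=O)[C@@]2(C)CCC[C@]2(C)C1 | intermediate
34 | (3aS,7aR)-6-{[(2R)-6-methoxy-2,8-dimethyl-2H-chromen-2-yl]methyl}-3a,7a-dimethyl-5-[2-methyl-2-(triethylsilyloxy)propyl]-1,2,3,3a,7,7a-hexahydro-4H-inden-4-one | COc1cc(C)c2c(c1)C=C[C@@](C)(CC1=C(CC(C)(C)O[Si](CC)(CC)CC)C(=O)[C@@]3(C)CCC[C@]3(C)C1)O2 | intermediate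
35 | (3aS,7aR)-5-(2-hydroxy-2-methylpropyl)-6-{[(2R)-6-methoxy-2,8-dimethyl-2H-chromen-2-yl]methyl}-3a,7a-dimethyl-1,2,3,3a,7,7a-hexahydro-4H-inden-4-one | COc1cc(C)c2c(c1)C=C[C@@](C)(CC1=C(CC(C)(C)O)C(=O)[C@@]3(C)CCC[C@]3(C)C1)O2 | target

## Step count and least certain steps

Total step count: 22. Longest linear sequence: 18 steps (steps 1–5, 7–11, 13–16, 19–22).

**Step 21 (key step).** The most likely failure is isomerisation of the Z double bond to E under palladium at 80 °C, which takes O1 out of reach of C8a. Loss of the triflate by attack of base at sulfur before oxidative addition, and fragmentation of the palladium alkoxide by β-carbon elimination towards the ring-C olefin, are further leaks. Fallback, from 33 back to 34: the styrenyl double bond of 33 is saturated with diimide (2-nitrobenzenesulfonylhydrazide, Et3N) to give the saturated aryl triflate F1. The same etherification, now on a flexible saturated tether as in the known chroman closures, gives chroman F2. Dehydrogenation of the benzylic C3–C4 bond with DDQ in hot benzene restores the double bond and rejoins the route at 34.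

**Step 2.** Poor facial discrimination by the menthyl groups on a tetrasubstituted enolate, or closure to the cis diester, would erode the stereochemical purity of both ring-fusion centres. Fallback, from 1 back to 8: Fischer esterification of 1 with methanol gives dimethyl 2,3-dimethylsuccinate F3. The same double alkylation with 4, without auxiliary, gives the racemic trans diester F4, separated from the meso cis isomer. Saponification with KOH in hot aqueous ethylene glycol and classical resolution with 1-phenylethylamine (enantiomer chosen for the configuration required) give the (1S,2S) diacid F5. LiAlH4 reduction of F5 rejoins the route at 8.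

**Step 5.** Displacement at the doubly hindered neopentyl carbon may be too slow, and at the temperature then needed ionisation with Wagner–Meerwein ring expansion can compete. Fallback, from 9 back to 15, avoiding any substitution at C7: Swern oxidation of 9 gives aldehyde F6. Wittig reaction with Ph3P=CHOMe gives enol ether F7, and mild acid hydrolysis gives the homologous aldehyde F8. Addition of the Grignard reagent from bromide F9 (made by silylation of 4-bromo-2-methylbutan-2-ol) gives alcohol F10. Oxidation with Dess–Martin periodinane rejoins the route at 15.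

**Step 11 (with step 10).** The bromomethyl group withdraws electron density from the carbinol carbon and may slow the [3,3] shift of the chromate ester, so that elimination to a diene or plain decomposition takes over. In step 10, closure of the bromohydrin alkoxide to the epoxide and direct addition of n-BuLi are the competing processes. Fallback, from 18 back to 20: [(4-methoxybenzyloxy)methyl]lithium, from tributyl{[(4-methoxybenzyl)oxy]methyl}stannane and n-BuLi, adds 1,2 to 18 to give tertiary allylic alcohol F11. Oxidative transposition with pyridinium chlorochromate gives enone ether F12, and DDQ releases allylic alcohol F13. CBr4/PPh3 converts F13 into 20.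

**Step 13.** The lithium enolate is a strong base and 20 has acidic γ-hydrogens, so proton transfer to the enolate, followed by decay of the resulting dienolate, can outrun SN2 substitution. Fallback, from 20 back to 26, removing the carbonyl before the union: iBu2AlH at −78 °C reduces the ketone of 20 to bromo alcohol F14. This is silylated in the same flask (Me3SiCl, imidazole) to F15, which has no acidic hydrogens. Alkylation of enolate 24 with F15 gives dioxolanone F16. LiAlH4 reduction with a dilute acid work-up opens the acetal, removes the trimethylsilyl group and rejoins the route at 26.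

## Further compounds

F1 | step 21 | 2-[(3S)-4-{(3aS,7aR)-3a,7a-dimethyl-5-[2-methyl-2-(triethylsilyloxy)propyl]-4-oxo-2,3,3a,4,7,7a-hexahydro-1H-inden-6-yl}-3-hydroxy-3-methylbutyl]-4-methoxy-6-methylphenyl trifluoromethanesulfonate | COc1cc(C)c(OS(=O)(=O)C(F)(F)F)c(c1)CC[C@](C)(O)CC1=C(CC(C)(C)O[Si](CC)(CC)CC)C(=O)[C@@]2(C)CCC[C@]2(C)C1
F2 | step 21 | (3aS,7aR)-6-{[(2S)-6-methoxy-2,8-dimethyl-3,4-dihydro-2H-chromen-2-yl]methyl}-3a,7a-dimethyl-5-[2-methyl-2-(triethylsilyloxy)propyl]-1,2,3,3a,7,7a-hexahydro-4H-inden-4-one | COc1cc(C)c2c(c1)CC[C@@](C)(CC1=C(CC(C)(C)O[Si](CC)(CC)CC)C(=O)[C@@]3(C)CCC[C@]3(C)C1)O2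
F3 | step 2 | dimethyl 2,3-dimethylsuccinate (stereoisomer mixture) | COC(=O)C(C)C(C)C(=O)OC
F4 | step 2 | dimethyl trans-1,2-dimethylcyclopentane-1,2-dicarboxylate (racemate; one enantiomer drawn) | COC(=O)[C@@]1(C)CCC[C@]1(C)C(=O)OC
F5 | step 2 | (1S,2S)-1,2-dimethylcyclopentane-1,2-dicarboxylic acid (first obtained as the racemate) | OC(=O)[C@@]1(C)CCC[C@]1(C)C(=O)O
F6 | step 5 | (1S,2S)-2-[(4-methoxybenzyloxy)methyl]-1,2-dimethylcyclopentane-1-carbaldehyde | COc1ccc(COC[C@@]2(C)CCC[C@]2(C)C=O)cc1
F7 | step 5 | 1-methoxy-4-({[(1S,2R)-2-(2-methoxyethenyl)-1,2-dimethylcyclopentyl]methoxy}methyl)benzene (E/Z mixture) | COc1ccc(COC[C@@]2(C)CCC[C@]2(C)C=COC)cc1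
F8 | step 5 | 2-{(1R,2S)-2-[(4-methoxybenzyloxy)methyl]-1,2-dimethylcyclopentyl}acetaldehyde | COc1ccc(COC[C@@]2(C)CCC[C@]2(C)CC=O)cc1
F9 | step 5 | [(4-bromo-2-methylbutan-2-yl)oxy]triethylsilane | CC[Si](CC)(CC)OC(C)(C)CCBr
F10 | step 5 | 1-{(1R,2S)-2-[(4-methoxybenzyloxy)methyl]-1,2-dimethylcyclopentyl}-5-methyl-5-(triethylsilyloxy)hexan-2-ol (C2 epimers) | COc1ccc(COC[C@@]2(C)CCC[C@]2(C)CC(O)CCC(C)(C)O[Si](CC)(CC)CC)cc1
F11 | step 11 | (3aR,7aR)-5-[(4-methoxybenzyloxy)methyl]-3a,7a-dimethyl-6-[2-methyl-2-(triethylsilyloxy)propyl]-2,3,3a,4,5,7a-hexahydro-1H-inden-5-ol (C5 epimers) | COc1ccc(COCC2(O)C[C@@]3(C)CCC[C@]3(C)C=C2CC(C)(C)O[Si](CC)(CC)CC)cc1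
F12 | step 11 | (3aS,7aR)-6-[(4-methoxybenzyloxy)methyl]-3a,7a-dimethyl-5-[2-methyl-2-(triethylsilyloxy)propyl]-1,2,3,3a,7,7a-hexahydro-4H-inden-4-one | COc1ccc(COCC2=C(CC(C)(C)O[Si](CC)(CC)CC)C(=O)[C@@]3(C)CCC[C@]3(C)C2)cc1
F13 | step 11 | (3aS,7aR)-6-(hydroxymethyl)-3a,7a-dimethyl-5-[2-methyl-2-(triethylsilyloxy)propyl]-1,2,3,3a,7,7a-hexahydro-4H-inden-4-one | OCC1=C(CC(C)(C)O[Si](CC)(CC)CC)C(=O)[C@@]2(C)CCC[C@]2(C)C1
F14 | step 13 | (3aS,7aR)-6-(bromomethyl)-3a,7a-dimethyl-5-[2-methyl-2-(triethylsilyloxy)propyl]-2,3,3a,4,7,7a-hexahydro-1H-inden-4-ol (C4 epimers) | BrCC1=C(CC(C)(C)O[Si](CC)(CC)CC)C(O)[C@@]2(C)CCC[C@]2(C)C1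
F15 | step 13 | {[(3aS,7aR)-6-(bromomethyl)-3a,7a-dimethyl-5-[2-methyl-2-(triethylsilyloxy)propyl]-2,3,3a,4,7,7a-hexahydro-1H-inden-4-yl]oxy}trimethylsilane (C4 epimers) | BrCC1=C(CC(C)(C)O[Si](CC)(CC)CC)C(O[Si](C)(C)C)[C@@]2(C)CCC[C@]2(C)C1
F16 | step 13 | (2S,5R)-2-tert-butyl-5-({(3aS,7aR)-3a,7a-dimethyl-5-[2-methyl-2-(triethylsilyloxy)propyl]-4-(trimethylsilyloxy)-2,3,3a,4,7,7a-hexahydro-1H-inden-6-yl}methyl)-5-methyl-1,3-dioxolan-4-one (C4 epimers) | C[C@]1(CC2=C(CC(C)(C)O[Si](CC)(CC)CC)C(O[Si](C)(C)C)[C@@]3(C)CCC[C@]3(C)C2)O[C@H](C(C)(C)C)OC1=O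
A1 | alternative 1 | bis[(1R,2S,5R)-menthyl] (1S,2S)-1,2-dimethylcyclopentane-1,2-dicarboxylate | CC(C)[C@@H]1CC[C@@H](C)C[C@H]1OC(=O)[C@@]2(C)CCC[C@]2(C)C(=O)O[C@@H]1C[C@H](C)CC[C@H]1C(C)C
A2 | alternative 2 | methyl 2-(trans-fused 3a,7a-dimethyl-4-oxo-1-vinyloctahydro-1H-inden-5-yl)acetate | C1[C@@H](CC(=O)OC)C(=O)[C@@]2(C)CC[C@H](C=C)[C@]2(C)C1
A3 | alternative 2 | methyl (6E)-3-(chlorocarbonyl)-6,7-dimethyl-12-(trimethylsilyl)dodeca-6,10-dienoate | COC(=O)CC(C(Cl)=O)CC/C(C)=C(C)/CCC=CC[Si](C)(C)C
A4 | alternative 3 | trans-fused 6-(tert-butyldimethylsilyloxymethyl)-3a,7a-dimethyl-5-(2-methylallyl)-1,2,3,3a,7,7a-hexahydro-4H-inden-4-one | CC(C)(C)[Si](C)(C)OCC1=C(CC(C)=C)C(=O)[C@@]2(C)CCC[C@]2(C)C1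
A5 | alternative 3 | 4-(tert-butyldimethylsilyloxy)-1-[(1S,2S)-2-(iodomethyl)-1,2-dimethylcyclopentyl]but-2-yn-1-one | CC(C)(C)[Si](C)(C)OCC#CC(=O)[C@@]1(C)CCC[C@]1(C)CI
A6 | alternative 3 | tributyl(2-methylprop-2-en-1-yl)stannane | CCCC[Sn](CCCC)(CCCC)CC(C)=C
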